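Remark: ent-kaurane locants are used for every compound (ring A = C1–C5 and C10; C6 on C5; C19 on C4; C20 and C9 on C10). The "upper face" of ring A is the face of the C4 methyl group; in the target C6, C9 and the C1 oxygen lie on it, and C19, C20 and H5 on the lower face.

## Structural features

The target is a 6,7-seco-ent-kaurane of the spirolactone type. It has a cyclohexane ring A (C1–C5, C10), a six-membered lactone (C10–C20–O–C7–C8–C9) joined to ring A at the spiro centre C10, and a bicyclo[3.2.1]octane (six-membered ring C: C8, C9, C11–C14; five-membered ring D: C8, C14, C13, C16, C15) joined to the lactone at the spiro centre C8 and fused to it along C8–C9. There are seven stereocentres: C4, C5, C10 and C1 are contiguous on ring A, C10–C9–C8 is a quaternary–tertiary–quaternary chain, and C13 is the second bridgehead. The α-methylene cyclopentanone (C15=O, C16=C17) is a strong Michael acceptor and must be made late. The acetates at C1 and C6 sit next to the free C19 hydroxyl and the lactone, so acyl transfer under base is a standing danger. The real difficulty is the C8–C9 bond between two fully substituted neighbours, together with the bridged bicycle that carries its ketone on quaternary C8; ring A is a separable problem of one stereotriad plus the C1 carbinol. The key step uses the fact that in the bicyclo[3.2.1]octane C12 is three atoms from C8 (through C11 and C9) and bonded to bridgehead C13, and that C13 is the β-carbon of the C15 ketone as soon as ring D holds a C13=C16 double bond. A C12 acyl anion equivalent can therefore add to C13 of a ring D cyclopentenone and close ring C.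

## Logic of the disconnections

**32 ⇒ 30.** The lactone C7–O bond is opened and both primary hydroxyls are covered: C7 becomes a methyl ester, O19 and O20 become silyl ethers. The lactone and the free C19 hydroxyl, next to two acetates, are the groups least tolerant of the basic steps that come before. The gain is an intermediate with no free hydroxyl. The forward step must remove both silyl groups without base and let O20 close on C7 unaided.

**30 ⇒ 27.** The exocyclic C16=C17 bond is cut. The α-methylene ketone cannot survive sulfur reagents or carbene catalysis, so C17 is the last carbon added. The gain is a plain ketone. The forward step needs enolisation at C16 only, which the quaternary C8 guarantees, but in the presence of two acetates.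

**27 ⇒ 25 (through 26).** A carbonyl group is added at C12. This creates the 1,4-relationship C12=O/C15=O, the retron of a conjugate acylation. Nothing is simplified yet, but the next cut becomes possible. Forward, the C12 carbonyl must be deleted while the C15 ketone stays, which relies on their different hindrance.

**25 ⇒ 24.** The C12–C13 bond is cut, C12 as an acyl anion equivalent (aldehyde) and C13 as the β-carbon of the C16=C13–C15=O enone. It is the one bond of the bicycle whose removal opens ring C and leaves ring D as a simple cyclopentenone. One ring, one bond and the C13 stereocentre disappear. The forward step demands umpolung of an enolisable aldehyde, 1,4- rather than 1,2-addition to a hindered enone, and a chain on C8 that can bridge the five-membered ring.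

**24 ⇒ 21 (through 23).** The C13=C16 unsaturation is removed and the aldehyde is masked as an acetal. Enone and free aldehyde are incompatible with the construction of C8–C9 and with hydrogenolysis at C6. The gain is a saturated β-keto ester. Forward, the ketone must be desaturated on its only enolisable side while the aldehyde is kept from enolising, so the acetal is carried until after the desaturation.

**21 ⇒ 16 + 17 (through 20, 19).** The C8–C9 bond is cut. The C12 aldehyde stands 1,5 to both the C15 ketone and the C7 ester, the retron of a Michael addition of a β-keto ester to an enal. The cut divides the molecule into ring A and a commercial ring D piece and removes two stereocentres. The forward step must join a quaternary carbon to a β-carbon that is itself next to quaternary C10, with control of C9 (enal face) and C8 (enol face).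

**16 ⇒ 14 + 15.** The C9=C11 double bond is cut by a two-carbon olefination. The gain is a ring A aldehyde without side chain. The forward step must olefinate an α-quaternary aldehyde with (E)-selectivity.

**14 ⇒ 9 (through 13, 12, 11, 10).** Functional groups on ring A are interconverted: the C9 aldehyde goes back to an ester, the C1 acetate to a ketone, the C19 and C20 silyl ethers to an aldehyde and a free hydroxymethyl group. Every oxygen of ring A then derives from one β-keto ester aldehyde. Forward, the C1 ketone must be reduced from the lower face, and the C9 ester may be reduced only after O20 is protected, so that the two CH2O groups on C10 stay distinct.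

**9 ⇒ 8.** The C10–C20 bond is cut (aldol with a one-carbon electrophile). The quaternary centre C10 disappears and an enolisable β-keto ester remains. The forward step must bring C20 in trans to C6.

**8 ⇒ 3 + 6 (through 7).** C5–C10 and C3–C4 are cut in a [4+2] sense. Ring A with its C4/C5 pair falls apart into an (E)-enal and a 2-silyloxydiene, both acyclic and achiral. The forward step must control the face of an α-methyl enal with a chiral Lewis acid, and the orientation of the partners.

**3 ⇒ 1 + 2 and 6 ⇒ 4.** The enal C=C bond is cut by a Wittig disconnection, and the diene is traced to a β-methoxy β-keto ester by elimination and O-silylation. Both reach commercial materials. The diene must be formed with the ester on the outside of the s-cis diene.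

## Other disconnections considered

**Alternative 1:** The cut takes out C8–C9 and C13–C14 together, so ring C and the lactone ring open at once. The precursor is the C20 ester A1, in which an α-propargyl acrylate (C8 with its exocyclic C14) is tethered through O20 to a 2-silyloxydiene on C10 (C9, C11, C12, C13). Forward, heating A1 would give the tricyclic spirolactone silyl enol ether A2 by an ester-tethered intramolecular Diels–Alder reaction.

- In its favour: two C–C bonds, two rings and the quaternary centre C8 arise in one step. The crowded C8–C9 bond forms inside a tethered transition state and not in a bimolecular addition, which is a real advantage over step 11 of the chosen plan. The lactone is in place early, and the propargyl group could later close ring D onto C13 and deliver the exocyclic methylene directly.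
- Against it here: an ester tether must leave its preferred extended conformation to reach the diene, so such cycloadditions need high temperature, where a silyl enol ether diene and a 1,1-disubstituted acrylate are prone to side reactions. The relative configuration of C8 and C9 depends on an endo/exo preference that the tether does not clearly impose. The enol ether of A2 lies on the C11 side of C12, so ring D closure at C13 would need regiocontrolled re-enolisation. C15 arrives without oxygen, so a late allylic oxidation beside the finished methylene group is required, and the C12 oxygen must still be removed.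
- Comparison: structurally both plans pass through a ring A–ring C array with an oxygen at C12 that is deleted later, so they are equal there. Mechanistically the alternative is pericyclic and sets C8 and C9 in one event, whereas the chosen plan uses two polar steps but brings ring D with its C15 ketone from a commercial keto ester. In step count the alternative is probably equal or slightly shorter up to the tricycle and longer afterwards.

**Alternative 2:** The cut is C5–C10 and C3–C4 of ring A. Forward, a chiral oxazaborolidinium Lewis acid would promote the [4+2] addition of silyloxydiene 6 to (E)-enal 3 and give the ring A silyl enol ether aldehyde ester A3.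

- In its favour: the quaternary centre C4 and its neighbour C5 are set in one catalytic step from two achiral partners. The (E)-geometry of the enal becomes the cis relation of the C4 methyl and C6, and the C1 oxygen and the C10 ester arrive in the right places.
- Against it as the centre of the plan: it solves the easier half of the molecule and leaves C8–C9, ring C and the bicycle open. A trisubstituted enal and an ester-bearing diene are not the most reactive pair.
- Comparison: this disconnection complements the Stetter closure and does not compete with it. For ring A it is judged equal or superior to any other entry, and it is used as step 3 of the chosen route, where A3 is the C10-defined form of intermediate 7. It removes more bonds and stereocentres than the chosen key step, but in the less demanding region. Mechanistically it is a concerted, catalyst-controlled cycloaddition. In step economy it is neutral, because it is part of both plans.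

**Alternative 3:** The cut removes C13–C16 and C12–C16, that is ring D together with a cyclopropane. It leads back to diazoketone A4, in which C8 of a ring C cyclohexene (C12=C13) carries the COCHN2 group and the lactone is already closed. Forward, Rh2(OAc)4 would convert A4 into a carbenoid at C16 that adds to the C12=C13 bond and gives the pentacyclic cyclopropyl ketone A5. Reductive cleavage of the C12–C16 bond would then uncover the bicyclo[3.2.1]octan-15-one.

- In its favour: intramolecular cyclopropanation of unsaturated diazoketones is dependable, and C13 is fixed by the tether as in the chosen plan. The C15 ketone is delivered directly and no oxygen is left at C12, so steps 17 and 18 would have no counterpart; on this point the alternative is better.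
- Against it here: A4 still contains the C8–C9 bond and the quaternary C8, so the hardest bond is only moved earlier and the commercial ring D keto ester can no longer be used. The diazoketone must be made from a neopentyl acid in the presence of the lactone and two acetates. The ring opening must break C12–C16 and not C13–C16 (which would give a bicyclo[2.2.2]octane), and must use a reagent such as SmI2 that spares acetates and lactone.
- Comparison: structurally the alternative reaches the ketone without a superfluous oxygen (better). Mechanistically it replaces a catalytic umpolung step by a carbenoid addition plus a reductive fragmentation, comparable in risk. In step economy the two steps saved at C12 are likely spent on the longer, linear construction of A4.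

Key step: step 16

## Route

Step 1
Reactants: 1 benzyloxyacetaldehyde; 2 2-(triphenyl-λ5-phosphanylidene)propanal
Product: 3 (E)-4-(benzyloxy)-2-methylbut-2-enal
Conditions: PhMe, 80 °C
Reagents that add atoms: none
Why: Wittig olefination with a formyl-stabilised ylide; the ylide reacts only with the unhindered aldehyde 1 and gives the thermodynamically preferred (E)-trisubstituted enal.

Step 2
Reactants: 4 methyl 5-methoxy-3-oxopentanoate
Product: 6 methyl (2Z)-3-[(tert-butyldimethylsilyl)oxy]penta-2,4-dienoate, via lithium dienolate 5 (not isolated)
Conditions: LiN(iPr)2 (2.1 equiv), THF, −78 → −20 °C; then tBuMe2SiOTf (2.2 equiv), −78 °C → rt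
Reagents that add atoms: tert-butyldimethylsilyl trifluoromethanesulfonate, CC(C)(C)[Si](C)(C)OS(=O)(=O)C(F)(F)F
Why: Double deprotonation gives the 2,4-dianion of the β-keto ester, whose C4 carbanion expels the C5 methoxide (E1cB) to leave the chelated lithium enolate 5 of the vinyl ketone; no free vinyl ketone is present, so it cannot polymerise. O-Silylation of the chelated enolate keeps ester and silyloxy group cis, which places the ester on the outside of the s-cis diene.

Step 3
Reactants: 3 (E)-4-(benzyloxy)-2-methylbut-2-enal; 6 methyl (2Z)-3-[(tert-butyldimethylsilyl)oxy]penta-2,4-dienoate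
Product: 8 methyl (5S,6S)-6-[(benzyloxy)methyl]-5-formyl-5-methyl-2-oxocyclohexane-1-carboxylate (C10 epimers), via silyl enol ether cycloadduct 7 (not isolated)
Conditions: (R)-B-(o-tolyl)oxazaborolidine from (R)-α,α-diphenylprolinol (20 mol%), Tf2NH (18 mol%), CH2Cl2, −78 → −40 °C; then 1 M HCl, THF, 0 °C
Reagents that add atoms: none
Why: Enantioselective Diels–Alder reaction under chiral oxazaborolidinium catalysis; the enal is held on boron s-trans with a formyl C–H···O contact over a catalyst phenyl group, so the diene adds to the open C4 si face (the enantiomeric catalyst is equally available should the sense need inverting). The silyloxy group directs the nucleophilic diene terminus C10 to the enal β-carbon C5 (bonds C5–C10 and C3–C4), and suprafacial addition turns the (E)-geometry into the cis C4-methyl/C6 relation. Acid hydrolysis gives the β-keto ester; C10 is uncontrolled here and is set in step 4.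

Step 4
Reactants: 8 methyl (5S,6S)-6-[(benzyloxy)methyl]-5-formyl-5-methyl-2-oxocyclohexane-1-carboxylate
Product: 9 methyl (1S,5S,6R)-6-[(benzyloxy)methyl]-5-formyl-1-(hydroxymethyl)-5-methyl-2-oxocyclohexane-1-carboxylate
Conditions: 37% aq. CH2O, KHCO3, THF, rt
Reagents that add atoms: formaldehyde, C=O
Why: Aldol addition of the β-keto ester to formaldehyde (hydroxymethylation); the electrophile should enter anti to the neighbouring C6 group. The addition is reversible, and the isomer with C20 cis to the C19 formyl group can be held as a lactol, so kinetic and thermodynamic preferences point to the same C10 configuration.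

Step 5
Reactants: 9 methyl (1S,5S,6R)-6-[(benzyloxy)methyl]-5-formyl-1-(hydroxymethyl)-5-methyl-2-oxocyclohexane-1-carboxylate
Product: 10 methyl 6-[(benzyloxy)methyl]-2-hydroxy-1,5-bis(hydroxymethyl)-5-methylcyclohexane-1-carboxylate (ring A triol; C1–OH on the upper face)
Conditions: Me4NBH(OAc)3, MeCN/AcOH, −20 °C → rt
Reagents that add atoms: none
Why: Hydroxyl-directed triacetoxyborohydride reduction; the aldehyde is reduced, and the C1 ketone receives hydride intramolecularly from boron bound to the lower-face O20 (or O19), so the new C1 hydroxyl is on the upper face, trans to C20. The acidic medium prevents retro-aldol loss of formaldehyde and the ester is untouched.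

Step 6
Reactants: 10 ring A triol
Product: 11 C19,C20-bis(tert-butyldimethylsilyl) ether of 10 (C1–OH free)
Conditions: tBuMe2SiCl (2.2 equiv), imidazole, DMF, 0 °C → rt
Reagents that add atoms: tert-butyldimethylsilyl chloride, CC(C)(C)[Si](C)(C)Cl
Why: Silyl ether formation; the two primary hydroxyls react, while the secondary C1 hydroxyl next to quaternary C10 should not react under these conditions.

Step 7
Reactants: 11 bis-silyl ether ester
Product: 12 ring A diol (C9 CH2OH on C10 and C1–OH free; O19 and O20 silylated; O6 benzylated)
Conditions: LiAlH4, THF, 0 °C → rt
Reagents that add atoms: none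
Why: Hydride reduction of the ester to the primary alcohol; silyl and benzyl ethers are inert, and C9 stays distinct from C20 because O20 is silylated.

Step 8
Reactants: 12 ring A diol
Product: 13 ring A β-hydroxy aldehyde (C9 formyl on C10; C1–OH free)
Conditions: TEMPO (cat.), PhI(OAc)2, CH2Cl2, rt
Reagents that add atoms: none
Why: Oxoammonium (TEMPO) oxidation is selective for the primary alcohol over the hindered secondary C1 hydroxyl; the aldehyde has no α-hydrogen and cannot epimerise or eliminate.

Step 9
Reactants: 13 ring A β-hydroxy aldehyde
Product: 14 ring A β-acetoxy aldehyde (C1 acetate)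
Conditions: Ac2O, pyridine, DMAP (cat.), CH2Cl2, rt
Reagents that add atoms: acetic anhydride, CC(=O)OC(C)=O
Why: DMAP-catalysed acetylation installs the C1 acetate of the target; it also blocks retro-aldol cleavage of the β-hydroxy aldehyde and later lactol formation between O1 and C12.

Step 10
Reactants: 14 ring A β-acetoxy aldehyde; 15 2-(triphenyl-λ5-phosphanylidene)acetaldehyde
Product: 16 ring A (E)-enal (C9=C11–C12HO on C10)
Conditions: PhMe, 90 °C
Reagents that add atoms: none
Why: Wittig olefination with the formyl-stabilised ylide gives the (E)-enal; heating is needed for the α-quaternary aldehyde, and the conjugated product is less electrophilic than 14, which limits a second homologation.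

Step 11
Reactants: 16 ring A (E)-enal; 17 methyl 2-oxocyclopentane-1-carboxylate
Product: 19 dimethyl acetal of the Michael adduct (C8 and C9 as in the target), via Michael aldehyde 18 (not isolated)
Conditions: (S)-2-[diphenyl(trimethylsilyloxy)methyl]pyrrolidine (20 mol%), PhCO2H (20 mol%), PhMe, 23 → 40 °C; then HC(OMe)3, PPTS (cat.), MeOH, 0 °C
Reagents that add atoms: trimethyl orthoformate, COC(OC)OC; methanol, CO
Why: Iminium-ion-catalysed Michael addition, then acetalisation in the same flask. The diphenyl(silyloxy)methyl group of the (S)-amine blocks one face of the (E), s-trans iminium ion, so the enol of 17 adds to the other face of C9, which is the configuration required. At C8 the five-membered ring of the enol should turn away from quaternary C10 with the flat enol carbon C15, not the C14 methylene, next to C10, which gives the required C8 configuration.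

Step 12
Reactants: 19 dimethyl acetal of the Michael adduct
Product: 20 C6 primary alcohol
Conditions: H2 (1 atm), Pd/C, EtOAc, rt
Reagents that add atoms: none
Why: Hydrogenolysis of the benzyl ether at the last stage that holds no alkene; ketone, acetal, esters and silyl ethers are inert in a neutral aprotic solvent.

Step 13
Reactants: 20 C6 primary alcohol
Product: 21 C1,C6-diacetate
Conditions: Ac2O, pyridine, DMAP (cat.), CH2Cl2, rt
Reagents that add atoms: acetic anhydride, CC(=O)OC(C)=O
Why: Acetylation of the primary hydroxyl gives the C6 acetate of the target; C8 is quaternary, so the β-keto ester cannot form an enol acetate.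

Step 14
Reactants: 21 C1,C6-diacetate
Product: 23 cyclopentenone dimethyl acetal (C16=C13), via trimethylsilyl enol ether 22 (not isolated)
Conditions: LiN(SiMe3)2, Me3SiCl, THF, −78 °C; then Pd(OAc)2, MeCN, rt
Reagents that add atoms: none
Why: Saegusa oxidation; the cyclopentanone can enolise only towards C16 because C8 is quaternary, and its α-hydrogens are far more acidic than those of the acetates, so in situ silylation is selective. Palladation of the enol ether and β-hydride elimination give the C16=C13 enone; the acetal keeps the aldehyde from enolising.

Step 15
Reactants: 23 cyclopentenone dimethyl acetal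
Product: 24 ring A–cyclopentenone aldehyde (key-step precursor)
Conditions: LiBF4, MeCN/H2O, rt
Reagents that add atoms: water, O
Why: Mild Lewis-acid-assisted acetal hydrolysis releases the aldehyde immediately before use; silyl ethers, acetates and the enone are not affected.

Step 16
Reactants: 24 ring A–cyclopentenone aldehyde
Product: 25 bicyclo[3.2.1]octane-12,15-dione ester (key-step product)
Conditions: 2-(pentafluorophenyl)-6,7-dihydro-5H-pyrrolo[2,1-c][1,2,4]triazol-2-ium tetrafluoroborate (30 mol%), KN(SiMe3)2 (25 mol%), PhMe, 23 → 60 °C
Reagents that add atoms: none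
Why: The free carbene, made from the triazolium salt with slightly less than its own amount of base, adds to the C12 aldehyde, and proton transfer gives the Breslow intermediate, an acyl anion equivalent at C12. This adds to C13, the β-carbon of the C16=C13–C15=O enone, in a 6-exo-trig conjugate addition that closes ring C (C8–C9–C11–C12–C13–C14) across the 1,3-positions of the cyclopentenone; protonation at C16 and loss of the carbene give the C12 ketone. The closest known reaction type is the intramolecular Stetter reaction of aliphatic aldehydes with cyclic enones, used here in the less common bridging mode. C13 is the only new stereocentre and is controlled by the tether: the aldehyde chain is anchored at C8 of the same five-membered ring, so the bond can form only on the ring face that carries C9, which is the bicyclo[3.2.1]octane geometry of the target. The step needs conjugate addition to prevail over carbene-mediated 1,2-addition to the C15 carbonyl and over base-induced aldol or retro-Michael reactions of the aldehyde. The first is expected because addition to the neopentyl C15 carbonyl can revert while the 1,4-addition cannot, so on warming the material should drain to 25; the second because no base beyond the carbene is present, C8 is quaternary and cannot enolise, and acetates and silyl ethers are inert to the carbene.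

Step 17
Reactants: 25 bicyclo[3.2.1]octane-12,15-dione ester
Product: 26 C12 dithiolane
Conditions: HSCH2CH2SH, Zn(OTf)2, CH2Cl2, rt
Reagents that add atoms: ethane-1,2-dithiol, SCCS
Why: Lewis-acid-catalysed dithioketalisation; the six-ring carbonyl C12 should react, while the C15 carbonyl, flanked by quaternary C8 in the five-membered ring, should not. Zn(OTf)2 is mild enough for the silyl ethers and acetates.

Step 18
Reactants: 26 C12 dithiolane
Product: 27 bicyclo[3.2.1]octan-15-one ester
Conditions: Raney Ni (W-2, acetone-washed), EtOH, rt
Reagents that add atoms: none
Why: Raney Ni desulfurisation replaces the two C–S bonds by C–H and so removes the C12 oxygen; short contact with deactivated catalyst should leave the hindered C15 ketone unreduced.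

Step 19
Reactants: 27 bicyclo[3.2.1]octan-15-one ester
Product: 30 16-methylene-15-ketone ester, via Mannich base 28 (not isolated), via methiodide 29 (not isolated)
Conditions: LiN(SiMe3)2, THF, −78 °C; Me2N=CH2 I, −78 °C → rt; then MeI, CH2Cl2, rt; then DBU, rt
Reagents that add atoms: dimethyl(methylidene)ammonium iodide, C=[N+](C)C.[I-]
Why: α-Methylenation by a Mannich reaction of the lithium enolate (only C16 is enolisable, and it is more acidic than the acetates), N-methylation and E1cB loss of trimethylamine. It is placed after all nucleophilic and reductive steps because the enone is a Michael acceptor.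

Step 20
Reactants: 30 16-methylene-15-ketone ester
Product: 32 target spirolactone CNP0370815.4, via hydroxy ester 31 (not isolated)
Conditions: HF·pyridine, THF/pyridine, 0 → 40 °C
Reagents that add atoms: none
Why: Fluoride cleavage of both silyl ethers in an acidic medium; the freed C20 hydroxyl then lactonises onto the neighbouring C7 ester (six-membered ring, loss of methanol), while the C19 hydroxyl stays free. No base is present, so neither acetate should migrate and the enone is not attacked.

## Compound list

1 | benzyloxyacetaldehyde | O=CCOCc1ccccc1 | starting material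
2 | 2-(triphenyl-λ5-phosphanylidene)propanal | CC(C=O)=P(c1ccccc1)(c1ccccc1)c1ccccc1 | starting material
3 | (E)-4-(benzyloxy)-2-methylbut-2-enal | O=C/C(C)=C/COCc1ccccc1 | intermediate
4 | methyl 5-methoxy-3-oxopentanoate | COCCC(=O)CC(=O)OC | starting material
5 | lithium (Z)-dienolate of methyl 3-oxopent-4-enoate | [Li+].COC(=O)/C=C(\[O-])C=C | intermediate
6 | methyl (2Z)-3-[(tert-butyldimethylsilyl)oxy]penta-2,4-dienoate | COC(=O)/C=C(\O[Si](C)(C)C(C)(C)C)C=C | intermediate
7 | methyl (5S,6S)-6-[(benzyloxy)methyl]-2-[(tert-butyldimethylsilyl)oxy]-5-formyl-5-methylcyclohex-2-ene-1-carboxylate (ring A silyl enol ether; C10 not controlled) | COC(=O)C1C(O[Si](C)(C)C(C)(C)C)=CC[C@](C)(C=O)[C@H]1COCc1ccccc1 | intermediate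
8 | methyl (5S,6S)-6-[(benzyloxy)methyl]-5-formyl-5-methyl-2-oxocyclohexane-1-carboxylate (ring A β-keto ester; C10 epimers and enol) | COC(=O)C1C(=O)CC[C@](C)(C=O)[C@H]1COCc1ccccc1 | intermediate
9 | methyl (1S,5S,6R)-6-[(benzyloxy)methyl]-5-formyl-1-(hydroxymethyl)-5-methyl-2-oxocyclohexane-1-carboxylate (C20 on the lower face, cis to the C19 formyl group; may exist as the C19/O20 lactol) | COC(=O)[C@@]1(CO)C(=O)CC[C@](C)(C=O)[C@H]1COCc1ccccc1 | intermediate
10 | methyl 6-[(benzyloxy)methyl]-2-hydroxy-1,5-bis(hydroxymethyl)-5-methylcyclohexane-1-carboxylate (ring A triol; C1–OH, CO2Me, C6 and C4 methyl on the upper face; C19 and C20 on the lower face) | COC(=O)[C@@]1(CO)[C@@H](O)CC[C@](C)(CO)[C@H]1COCc1ccccc1 | intermediate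
11 | C19,C20-bis(tert-butyldimethylsilyl) ether of 10 (C1–OH free) | COC(=O)[C@@]1(CO[Si](C)(C)C(C)(C)C)[C@@H](O)CC[C@](C)(CO[Si](C)(C)C(C)(C)C)[C@H]1COCc1ccccc1 | intermediate
12 | ring A diol (C9 CH2OH and C1–OH free; O19, O20 silylated; O6 benzylated) | OC[C@@]1(CO[Si](C)(C)C(C)(C)C)[C@@H](O)CC[C@](C)(CO[Si](C)(C)C(C)(C)C)[C@H]1COCc1ccccc1 | intermediate
13 | ring A β-hydroxy aldehyde (C9 formyl on C10; C1–OH free) | O=C[C@@]1(CO[Si](C)(C)C(C)(C)C)[C@@H](O)CC[C@](C)(CO[Si](C)(C)C(C)(C)C)[C@H]1COCc1ccccc1 | intermediate
14 | ring A β-acetoxy aldehyde (C1 acetate) | O=C[C@@]1(CO[Si](C)(C)C(C)(C)C)[C@@H](OC(C)=O)CC[C@](C)(CO[Si](C)(C)C(C)(C)C)[C@H]1COCc1ccccc1 | intermediate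
15 | 2-(triphenyl-λ5-phosphanylidene)acetaldehyde | O=CC=P(c1ccccc1)(c1ccccc1)c1ccccc1 | starting material
16 | ring A (E)-enal (C9=C11–C12HO on C10; C1 acetate; O6 benzyl; O19, O20 silyl) | O=C/C=C/[C@@]1(CO[Si](C)(C)C(C)(C)C)[C@@H](OC(C)=O)CC[C@](C)(CO[Si](C)(C)C(C)(C)C)[C@H]1COCc1ccccc1 | intermediate
17 | methyl 2-oxocyclopentane-1-carboxylate | COC(=O)C1CCCC1=O | starting material
18 | Michael adduct aldehyde (C12 aldehyde; methyl 2-oxocyclopentane-1-carboxylate unit bonded through C8 to C9; C8 and C9 as in the target) | O=CC[C@H]([C@@]2(C(=O)OC)CCCC2=O)[C@@]1(CO[Si](C)(C)C(C)(C)C)[C@@H](OC(C)=O)CC[C@](C)(CO[Si](C)(C)C(C)(C)C)[C@H]1COCc1ccccc1 | intermediate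
19 | dimethyl acetal of 18 | COC(OC)C[C@H]([C@@]2(C(=O)OC)CCCC2=O)[C@@]1(CO[Si](C)(C)C(C)(C)C)[C@@H](OC(C)=O)CC[C@](C)(CO[Si](C)(C)C(C)(C)C)[C@H]1COCc1ccccc1 | intermediate
20 | C6 primary alcohol (debenzylated 19) | COC(OC)C[C@H]([C@@]2(C(=O)OC)CCCC2=O)[C@@]1(CO[Si](C)(C)C(C)(C)C)[C@@H](OC(C)=O)CC[C@](C)(CO[Si](C)(C)C(C)(C)C)[C@H]1CO | intermediate
21 | C1,C6-diacetate (cyclopentanone, dimethyl acetal) | COC(OC)C[C@H]([C@@]2(C(=O)OC)CCCC2=O)[C@@]1(CO[Si](C)(C)C(C)(C)C)[C@@H](OC(C)=O)CC[C@](C)(CO[Si](C)(C)C(C)(C)C)[C@H]1COC(C)=O | intermediate
22 | trimethylsilyl enol ether of 21 (C15–OSiMe3, C15=C16) | COC(OC)C[C@H]([C@@]2(C(=O)OC)CCC=C2O[Si](C)(C)C)[C@@]1(CO[Si](C)(C)C(C)(C)C)[C@@H](OC(C)=O)CC[C@](C)(CO[Si](C)(C)C(C)(C)C)[C@H]1COC(C)=O | intermediate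
23 | cyclopentenone dimethyl acetal (C16=C13) | COC(OC)C[C@H]([C@@]2(C(=O)OC)CC=CC2=O)[C@@]1(CO[Si](C)(C)C(C)(C)C)[C@@H](OC(C)=O)CC[C@](C)(CO[Si](C)(C)C(C)(C)C)[C@H]1COC(C)=O | intermediate
24 | ring A–cyclopentenone aldehyde (key-step precursor) | O=CC[C@H]([C@@]2(C(=O)OC)CC=CC2=O)[C@@]1(CO[Si](C)(C)C(C)(C)C)[C@@H](OC(C)=O)CC[C@](C)(CO[Si](C)(C)C(C)(C)C)[C@H]1COC(C)=O | intermediate
25 | bicyclo[3.2.1]octane-12,15-dione ester (key-step product) | C1C(=O)[C@]2(C(=O)OC)C[C@H]1C(=O)C[C@H]2[C@@]1(CO[Si](C)(C)C(C)(C)C)[C@@H](OC(C)=O)CC[C@](C)(CO[Si](C)(C)C(C)(C)C)[C@H]1COC(C)=O | intermediate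
26 | C12 dithiolane of 25 | C1C(=O)[C@]2(C(=O)OC)C[C@H]1C3(SCCS3)C[C@H]2[C@@]1(CO[Si](C)(C)C(C)(C)C)[C@@H](OC(C)=O)CC[C@](C)(CO[Si](C)(C)C(C)(C)C)[C@H]1COC(C)=O | intermediate
27 | bicyclo[3.2.1]octan-15-one ester (C12 = CH2) | C1C(=O)[C@]2(C(=O)OC)C[C@H]1CC[C@H]2[C@@]1(CO[Si](C)(C)C(C)(C)C)[C@@H](OC(C)=O)CC[C@](C)(CO[Si](C)(C)C(C)(C)C)[C@H]1COC(C)=O | intermediate
28 | 16-(dimethylaminomethyl)-15-ketone (Mannich base; C16 not defined) | CN(C)CC1C(=O)[C@]2(C(=O)OC)C[C@H]1CC[C@H]2[C@@]1(CO[Si](C)(C)C(C)(C)C)[C@@H](OC(C)=O)CC[C@](C)(CO[Si](C)(C)C(C)(C)C)[C@H]1COC(C)=O | intermediate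
29 | N-methyl quaternary iodide of 28 | C[N+](C)(C)CC1C(=O)[C@]2(C(=O)OC)C[C@H]1CC[C@H]2[C@@]1(CO[Si](C)(C)C(C)(C)C)[C@@H](OC(C)=O)CC[C@](C)(CO[Si](C)(C)C(C)(C)C)[C@H]1COC(C)=O.[I-] | intermediate
30 | 16-methylene-15-ketone ester (C7 methyl ester; O19, O20 silyl) | C=C1C(=O)[C@]2(C(=O)OC)C[C@H]1CC[C@H]2[C@@]1(CO[Si](C)(C)C(C)(C)C)[C@@H](OC(C)=O)CC[C@](C)(CO[Si](C)(C)C(C)(C)C)[C@H]1COC(C)=O | intermediate
31 | desilylated hydroxy ester (C19–OH and C20–OH free) | C=C1C(=O)[C@]2(C(=O)OC)C[C@H]1CC[C@H]2[C@@]1(CO)[C@@H](OC(C)=O)CC[C@](C)(CO)[C@H]1COC(C)=O | intermediate
32 | CNP0370815.4 (1,6-diacetoxy-19-hydroxy-15-oxo-6,7-seco-ent-kaur-16-ene 7,20-lactone) | C=C1C(=O)[C@]23C[C@H]1CC[C@H]2[C@@]1(COC3=O)[C@@H](OC(C)=O)CC[C@](C)(CO)[C@H]1COC(C)=O | target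

## Step count and least certain steps

Total steps: 20. Longest linear sequence: 19 steps (4 → 32 through steps 2–20; equally 1 → 32 through steps 1 and 3–20).

**Step 16 (key step).** The Breslow intermediate may be diverted into 1,2-addition at C15 without turnover, the enolisable aldehyde may undergo base-induced aldol condensation or retro-Michael fragmentation, or the bridging closure may simply be slow for strain reasons. Fallback: a reductive radical closure of the same bond. Starting from 24, SmI2 (tBuOH, THF, −78 °C) generates the C12 ketyl radical, which adds to C13 under the same tether control and gives the C12 hydroxy 15-ketone F1 (C12 carbinol epimers, a centre that is destroyed next). Oxidation of F1 with DMP (1,1,1-triacetoxy-1,1-dihydro-1,2-benziodoxol-3(1H)-one, CH2Cl2, NaHCO3) returns to the route at 25.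

**Step 11.** Bond formation at the neopentyl β-carbon C9 may be too slow or revert, and the relative topicity at C8 is the least controlled element of the route; a wrong C8 epimer cannot undergo the bridging closure of step 16. Fallback: a Mukaiyama–Michael addition with a preformed enol silane and silyl-cation activation in place of iminium catalysis. Keto ester 17 is converted (Me3SiCl, Et3N, DMF) into methyl 2-[(trimethylsilyl)oxy]cyclopent-1-ene-1-carboxylate F2. F2 is added to enal 16 with Tf2NH (cat.) in CH2Cl2 at −78 °C, a pathway with an early transition state that tolerates congested bond formation better, facial selectivity at C9 then coming from the substrate alone. Mild acidic work-up gives aldehyde 18, which is acetalised as in step 11 and returns to the route at 19.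

**Step 10.** Olefination of the α-quaternary aldehyde may be incomplete at temperatures where the product enal begins to react with a second equivalent of ylide. Fallback: a phosphonate homologation with redox adjustment, starting from 13 before acetylation. Horner–Wadsworth–Emmons reaction of 13 with triethyl phosphonoacetate (LiCl, DBU, MeCN) gives the hydroxy (E)-enoate F3. Reduction with iBu2AlH (CH2Cl2, −78 °C) gives the allylic diol F4, and MnO2 (CH2Cl2), which oxidises only the allylic alcohol, gives the hydroxy enal F5. Acetylation of F5 under the conditions of step 9 returns to the route at 16.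

**Step 17 (with step 18).** Chemoselectivity between the two ketones may be lost, the Lewis acid may cleave silyl ethers during thioketalisation, or the nickel may over-reduce C15. Fallback: a sulfur-free deoxygenation, starting from 25. p-Toluenesulfonyl hydrazide (EtOH, cat. AcOH) condenses with the less hindered C12 carbonyl to give the mono-tosylhydrazone F6. Catecholborane (CHCl3, 0 °C) followed by NaOAc·3H2O at reflux reduces it to the methylene compound, returning to the route at 27 and bypassing 26.

## Further compounds

F1 | step 16 | C12 hydroxy 15-ketone (bicyclo[3.2.1]octane; C12 carbinol epimers) | C1C(=O)[C@]2(C(=O)OC)C[C@H]1C(O)C[C@H]2[C@@]1(CO[Si](C)(C)C(C)(C)C)[C@@H](OC(C)=O)CC[C@](C)(CO[Si](C)(C)C(C)(C)C)[C@H]1COC(C)=O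
F2 | step 11 | methyl 2-[(trimethylsilyl)oxy]cyclopent-1-ene-1-carboxylate | COC(=O)C1=C(O[Si](C)(C)C)CCC1
F3 | step 10 | ring A hydroxy (E)-enoate (ethyl ester; C1–OH free) | CCOC(=O)/C=C/[C@@]1(CO[Si](C)(C)C(C)(C)C)[C@@H](O)CC[C@](C)(CO[Si](C)(C)C(C)(C)C)[C@H]1COCc1ccccc1
F4 | step 10 | ring A (E)-allylic alcohol (C12–OH and C1–OH free) | OC/C=C/[C@@]1(CO[Si](C)(C)C(C)(C)C)[C@@H](O)CC[C@](C)(CO[Si](C)(C)C(C)(C)C)[C@H]1COCc1ccccc1
F5 | step 10 | ring A hydroxy (E)-enal (C1–OH free) | O=C/C=C/[C@@]1(CO[Si](C)(C)C(C)(C)C)[C@@H](O)CC[C@](C)(CO[Si](C)(C)C(C)(C)C)[C@H]1COCc1ccccc1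
F6 | step 17 | C12 mono-tosylhydrazone of 25 | C1C(=O)[C@]2(C(=O)OC)C[C@H]1C(=NNS(=O)(=O)c3ccc(C)cc3)C[C@H]2[C@@]1(CO[Si](C)(C)C(C)(C)C)[C@@H](OC(C)=O)CC[C@](C)(CO[Si](C)(C)C(C)(C)C)[C@H]1COC(C)=O
A1 | alternative 1 | C20 2-(prop-2-yn-1-yl)acrylate of the ring A (E)-3-silyloxybuta-1,3-dienyl compound | C#CCC(=C)C(=O)OC[C@]1(/C=C/C(=C)O[Si](C)(C)C(C)(C)C)[C@@H](OC(C)=O)CC[C@](C)(CO[Si](C)(C)C(C)(C)C)[C@H]1COC(C)=O
A2 | alternative 1 | tricyclic spirolactone silyl enol ether | C#CC[C@]23CCC(O[Si](C)(C)C(C)(C)C)=C[C@H]2[C@@]1(COC3=O)[C@@H](OC(C)=O)CC[C@](C)(CO[Si](C)(C)C(C)(C)C)[C@H]1COC(C)=O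
A3 | alternative 2 | ring A silyl enol ether aldehyde ester (C10-defined form of 7) | COC(=O)[C@@H]1C(O[Si](C)(C)C(C)(C)C)=CC[C@](C)(C=O)[C@H]1COCc2ccccc2
A4 | alternative 3 | ring C cyclohexene spirolactone diazoketone | [N-]=[N+]=CC(=O)[C@]23CC=CC[C@H]2[C@@]1(COC3=O)[C@@H](OC(C)=O)CC[C@](C)(CO[Si](C)(C)C(C)(C)C)[C@H]1COC(C)=O
A5 | alternative 3 | pentacyclic cyclopropyl ketone | [C@H]14C(=O)[C@]23C[C@H]1[C@H]4C[C@H]2[C@@]1(COC3=O)[C@@H](OC(C)=O)CC[C@](C)(CO[Si](C)(C)C(C)(C)C)[C@H]1COC(C)=O
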